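At late times G stands still. In Thursday's run, with L at 0.75 mM, it reads 29.4 % at 5.00 min; in Saturday's, with L at 0.25 mM, it reads 29.8 % at 5.00 min. J is still climbing in both.

| setting | Thursday's | Saturday's | maple | alder |
|---|---|---|---|---|
| G | 10 mM | 10 mM | 10 mM | 10 mM |
| E | 0.70 equiv | 0.70 equiv | 0.700 equiv | 0.910 equiv |
| L | 0.75 mM | 0.25 mM | 0.500 mM | 0.500 mM |
| remark | run made earlier | run made earlier |  |  |
| time |  |  | 8.0 min | 8.0 min |

- Thursday's (time / min: G / %, J / %): 0.833: 30.5, 24.5; 1.50: 30.4, 37.2; 2.50: 29.8, 49.5; 3.00: 30.5, 52.9; 4.00: 29.4, 57.3; 5.00: 29.4, 59.3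
- Saturday's (time / min: G / %, J / %): 0.417: 29.3, 12.7; 0.667: 30.5, 20.9; 1.00: 30.5, 28.8; 2.00: 29.8, 45.1; 3.00: 30.2, 56.1; 5.00: 29.8, 64.5

(each reading ± 0.5 percentage points)

* part of the G that has reacted at the end, maple
* part of the G that has reacted at the end, alder
* what raising the equivalents of E from its lowest to its highest value here does to the part of the G that has reacted (changes below 5 percentage points count as none) (it rises / it falls / no change)

Read backwards, the reacted part of G is a steep wall and then a level, with the knee before the first reading. Saturday's run already shows 70.7 % reacted at 0.417 min, a mean slope of 17.0 mM min⁻¹. J crosses the G level later, between 0.833 min and 1.50 min in Thursday's run.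

I read the level as a rule, the reagent ceiling: c(E) charged over c(G) charged, with one E taken per G and E as limiting reagent. It is 70.0 % for maple and 91.0 % for alder.

Alder's knee comes later, so I check that it arrives in time. If Saturday's first reading hides at most two scatters of E, 0.100 mM, the second-order law bounds the rate constant of G + E from below. Alder keeps an excess of G of 0.900 mM, so its last E decays pseudo-first-order with a time constant of at most 0.452 min. That is far shorter than 8.0 min, so I commit to the ceilings.

The forecast gives 70 % (69.5 % to 70.5 %) for maple and 90.5 % (87.5 % to 91.3 %) for alder, a little under my ceiling, and its trend is: it rises. Its ground: “E is used up within seconds, one for one”.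

The flasks give 70.0 % for maple and 91.0 % for alder, and the trend is: it rises, a change of 21 percentage points, so the forecast stands. Alder ends with E at 0 % of its charge and G at 9.00 %, and its ceiling reads 91.0 %. With the other charges and the time held, c2 has moved by 5 points at 0.860 equiv or 0.960 equiv of E.

    G + E → D + Z (k = 98.1 M⁻¹ s⁻¹)
    D → J (k = 0.00936 s⁻¹)
    E + Z ⇌ Q, settled at all times (K = 49.4 M⁻¹)
    D + L → X (k = 2.55 M⁻¹ s⁻¹)

For a neighbour flask, maple with 0.420 equiv of E, the ceiling gives 42.0 %. The computed flask reacts 42.0 % of its G, leaving 58.0 %.

The runs come from a simulation on assumed constants, and the scatter is random.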